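**Retrosynthetic overview**
- The target comes from acetonide hydrolysis and alkene reduction, after a Cu-catalysed anti SN2 coupling of a C8 Grignard reagent with an enantioenriched allylic pivalate (C10 set by inversion). The pivalate comes from catalytic enantioselective desymmetrization of the meso epoxide of a meso cyclohexene-fused [3]-ladderane.
- The meso ladderene comes, after removal of two ester groups, from an intramolecular straight [2+2] photocycloaddition of a meso bis-enoate. This step forms C3–C6 and C4–C5, i.e. cyclobutanes B and C together.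
- The bis-enoate comes from Swern/Wittig homologation of the diol obtained from the maleic anhydride / cyclohexa-1,4-diene [2+2] photoadduct (cyclobutane A).
- Ring order: six-membered ring (bought), then ring A (step 1), then rings B and C in one operation (step 4). One catalytic event (step 8) fixes the absolute configuration of all ladder stereocentres.
- Enabling feature: cyclobutane ring A (C1–C2–C7–C8), cis-fused to the six-membered ring, carries the two alkenyl arms cis on C2 and C7 and stacks C3/C6 and C4/C5 face to face at about 3 Å. The CO2Me groups on C4/C5 make the arms absorb and are removed afterwards.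

Key step: step 4

Assumption: 2,2-dimethyl-1,3-dioxan-5-ol and both antipodes of the bicyclic diamine catalyst are taken as purchasable; the glycerol carbon of the target carries two identical CH2OH arms and needs no stereocontrol.
Numbering: ladder numbering of tetracyclo[6.4.0.0(2,7).0(3,6)]dodecane is used (C1/C8 six-ring/ring A fusion, C2/C7 ring A/B fusion, C3/C6 ring B/C fusion, C4/C5 terminal CH2, C9–C12 six-ring CH2, C10 chain-bearing), also for the carbons of the bis-enoate that become them.

Step 1
Reactants: 1 maleic anhydride; 2 cyclohexa-1,4-diene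
Product: 3 meso-cis,anti,cis-bicyclo[4.2.0]oct-3-ene-7,8-dicarboxylic anhydride
Conditions: hν (Pyrex, > 300 nm), acetophenone (sens.), EtOAc, 10 °C; 2 in excess; crystallization
Reagents that add atoms: none
Why: Sensitized [2+2] photocycloaddition via a triplet 1,4-biradical, in which the anhydride stays cis and the cis ring fusion with the anhydride anti to the six-membered ring should predominate on steric grounds, the crystalline meso adduct being separated from trans-fused isomers.

Step 2
Reactants: 3 meso anhydride
Product: 4 meso-cis,anti,cis-bicyclo[4.2.0]oct-3-ene-7,8-diyldimethanol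
Conditions: LiAlH4, THF, 0 °C to rt; aq. NaOH work-up
Reagents that add atoms: none
Why: Hydride reduction of a cyclic anhydride to the 1,4-diol, which touches no stereocentre and leaves the isolated alkene alone.

Step 3
Reactants: 4 meso diol
Product: 6 dimethyl (2E,2'E)-3,3'-(meso-cis,anti,cis-bicyclo[4.2.0]oct-3-ene-7,8-diyl)bis(prop-2-enoate), via dialdehyde 5 (not isolated)
Conditions: (COCl)2, DMSO, CH2Cl2, −78 °C; iPr2NEt; then Ph3P=CHCO2Me, −78 to 0 °C; product kept cold
Reagents that add atoms: methyl (triphenylphosphoranylidene)acetate, COC(=O)C=P(c1ccccc1)(c1ccccc1)c1ccccc1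
Why: Swern oxidation followed in the same flask by E-selective Wittig olefination with a stabilized ylide, so that the epimerizable cis-dialdehyde is consumed below 0 °C and the cis arrangement of the two arms is kept.

Step 4
Reactants: 6 meso bis-enoate
Product: 7 dimethyl meso-tetracyclo[6.4.0.0(2,7).0(3,6)]dodec-10-ene-4,5-dicarboxylate (all ring fusions cis; rings anti; esters cis and exo)
Conditions: hν (254 nm, quartz), degassed MeCN (2 mM), −20 °C
Reagents that add atoms: none
Why: Proposed new method: direct (unsensitized) excitation of the two (E)-enoate chromophores, which ring A holds cis and face to face (C3···C6 about 2.9 Å, C4···C5 about 3.4 Å), should give an intramolecular singlet excimer that collapses by a suprafacial–suprafacial [2+2] cycloaddition to the C3–C6 and C4–C5 bonds; the closest known reaction type is the ladderane-forming [2+2] photocycloaddition of conjugated alkenes pre-stacked by a template or by a first-formed cyclobutane (solid state, cyclophane-held polyene esters) and the intramolecular photodimerization of tethered cinnamates. Ring C (C3–C4–C5–C6) is the cyclobutane of the cycloaddition itself, and ring B (C2–C3–C6–C7) is closed by the C3–C6 bond, i.e. the straight (2,5/1,6) mode of the hexa-1,5-diene unit and not the crossed (1,5/2,6) mode. C3 and C6 are set cis to each other by the suprafacial addition and anti to ring A because the arms should react from the exo,exo conformer in which C4 and C5 point away from ring A; C4 and C5 carry the esters exo (from the E geometry) but are erased in step 6, so E/Z isomerization before closure is harmless. The step needs straight over crossed closure, and cycloaddition over Cope rearrangement and over cleavage of the bis-allylic C2–C7 bond; parallel pre-stacking within the topochemical distance, a singlet pathway (a sensitizer would give a triplet 1,2-biradical that follows the rule of five or fragments) and −20 °C are meant to secure this. The product does not absorb at 254 nm, so the energetically uphill formation of the strained ladder should not be reversed.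

Step 5
Reactants: 7 ladderane diester
Product: 8 meso-tetracyclo[6.4.0.0(2,7).0(3,6)]dodec-10-ene-4,5-dicarboxylic acid (cis and exo)
Conditions: LiOH, THF/MeOH/H2O, rt; then 1 M HCl
Reagents that add atoms: lithium hydroxide, [Li+].[OH-]
Why: Ester saponification, in which any epimerization at C4/C5 is irrelevant because both centres are removed in step 6.

Step 6
Reactants: 8 diacid
Product: 10 meso-(cis,anti,cis,anti,cis)-tetracyclo[6.4.0.0(2,7).0(3,6)]dodec-10-ene, via bis(thiohydroxamate) ester 9 (not isolated)
Conditions: 2-mercaptopyridine N-oxide, DCC, DMAP (cat.), CH2Cl2, 0 °C, dark; then t-BuSH (excess), hν (visible), 0 °C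
Reagents that add atoms: none
Why: Barton reductive decarboxylation (radical chain through the O-acyl thiohydroxamates), in which hydrogen transfer from excess thiol should outrun β-scission of the cyclobutyl radical and leave CH2 at C4 and C5.

Step 7
Reactants: 10 meso ladderene
Product: 11 meso-10,11-epoxytetracyclo[6.4.0.0(2,7).0(3,6)]dodecane (oxirane on the convex face; anti to ring A)
Conditions: mCPBA, NaHCO3, CH2Cl2, 0 °C
Reagents that add atoms: mCPBA, O=C(OO)c1cccc(Cl)c1
Why: Prilezhaev epoxidation, expected from the convex face of the cis-fused cyclohexene because the endo hydrogens of ring A shield the concave face.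

Step 8
Reactants: 11 meso epoxide
Product: 13 (10S)-tetracyclo[6.4.0.0(2,7).0(3,6)]dodec-11-en-10-yl pivalate (C–O on the convex face), via lithium alkoxide 12 (not isolated)
Conditions: 3-(pyrrolidin-1-ylmethyl)-2-azabicyclo[2.2.1]heptane (5 mol%, antipode that removes H-12), LDA (2 equiv), DBU (5 equiv), THF, 0 °C to rt; then Piv2O, 0 °C
Reagents that add atoms: pivalic anhydride, CC(C)(C)C(=O)OC(=O)C(C)(C)C
Why: Catalytic enantioselective epoxide-to-allylic-alcohol rearrangement (syn β-elimination by a chiral lithium amide regenerated by LDA), in which removal of one of the two enantiotopic syn hydrogens sets C10 as (S) and thereby the absolute configuration of the six ladder stereocentres, the alkoxide being trapped as the pivalate.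

Step 9
Reactants: 14 2,2-dimethyl-1,3-dioxan-5-ol; 15 1,8-dibromooctane
Product: 16 5-[(8-bromooctyl)oxy]-2,2-dimethyl-1,3-dioxane
Conditions: NaH, DMF, 0 °C to rt; 15 in excess
Reagents that add atoms: none
Why: Williamson ether synthesis, with excess dibromide to suppress double alkylation.

Step 10
Reactants: 13 allylic pivalate; 16 bromide
Product: 18 5-({8-[(10R)-tetracyclo[6.4.0.0(2,7).0(3,6)]dodec-11-en-10-yl]octyl}oxy)-2,2-dimethyl-1,3-dioxane (chain on the concave face; cis to ring A), via Grignard reagent 17 (not isolated)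
Conditions: 16, Mg, THF, rt; then 13, Li2CuCl4 (5 mol%), THF, −30 °C, fast addition
Reagents that add atoms: none
Why: Copper-catalysed allylic substitution with a Grignard reagent under α-selective (dialkylcuprate) conditions, in which oxidative addition anti to the pivalate and reductive elimination at the less hindered allyl terminus C10 (C12 is flanked by the ring fusion) should give net inversion and place the chain cis to ring A.

Step 11
Reactants: 18 alkene
Product: 19 5-({8-[(1R,2S,3S,6R,7R,8S,10S)-tetracyclo[6.4.0.0(2,7).0(3,6)]dodecan-10-yl]octyl}oxy)-2,2-dimethyl-1,3-dioxane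
Conditions: 2-nitrobenzenesulfonylhydrazide, Et3N, CH2Cl2, rt
Reagents that add atoms: none
Why: Diimide reduction (metal-free syn transfer of H2) of the cis-disubstituted alkene, which creates no stereocentre and avoids hydrogenolysis of the strained ladder.

Step 12
Reactants: 19 acetonide
Product: 20 2-({8-[(1R,2S,3S,6R,7R,8S,10S)-tetracyclo[6.4.0.0(2,7).0(3,6)]dodecan-10-yl]octyl}oxy)propane-1,3-diol
Conditions: 1 M HCl, THF/MeOH, rt
Reagents that add atoms: none
Why: Acid-catalysed acetonide hydrolysis, which releases the 1,3-diol under conditions that the ladder hydrocarbon should tolerate.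

**Compound list**
1 | maleic anhydride | O=C1OC(=O)C=C1 | starting material
2 | cyclohexa-1,4-diene | C1=CCC=CC1 | starting material
3 | meso-cis,anti,cis-bicyclo[4.2.0]oct-3-ene-7,8-dicarboxylic anhydride (cis ring fusion; anhydride on the cyclobutane face opposite the six-membered ring) | C1=CC[C@@H]2[C@H](C1)[C@H]1C(=O)OC(=O)[C@@H]21 | intermediate
4 | meso-cis,anti,cis-bicyclo[4.2.0]oct-3-ene-7,8-diyldimethanol | C1=CC[C@@H]2[C@H](C1)[C@@H](CO)[C@H]2CO | intermediate
5 | meso-cis,anti,cis-bicyclo[4.2.0]oct-3-ene-7,8-dicarbaldehyde | C1=CC[C@@H]2[C@H](C1)[C@@H](C=O)[C@H]2C=O | intermediate (not isolated)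
6 | dimethyl (2E,2'E)-3,3'-(meso-cis,anti,cis-bicyclo[4.2.0]oct-3-ene-7,8-diyl)bis(prop-2-enoate) | C1=CC[C@@H]2[C@H](C1)[C@@H](/C=C/C(=O)OC)[C@H]2/C=C/C(=O)OC | intermediate
7 | dimethyl meso-tetracyclo[6.4.0.0(2,7).0(3,6)]dodec-10-ene-4,5-dicarboxylate (all ring fusions cis; rings anti; esters cis and exo) | C1=CC[C@@H]2[C@H](C1)[C@H]1[C@@H]3[C@@H](C(=O)OC)[C@@H](C(=O)OC)[C@@H]3[C@@H]21 | intermediate
8 | meso-tetracyclo[6.4.0.0(2,7).0(3,6)]dodec-10-ene-4,5-dicarboxylic acid (cis, exo) | C1=CC[C@@H]2[C@H](C1)[C@H]1[C@@H]3[C@@H](C(=O)O)[C@@H](C(=O)O)[C@@H]3[C@@H]21 | intermediate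
9 | bis(2-thioxopyridin-1(2H)-yl) ester of 8 | C1=CC[C@@H]2[C@H](C1)[C@H]1[C@@H]3[C@@H](C(=O)ON4C=CC=CC4=S)[C@@H](C(=O)ON4C=CC=CC4=S)[C@@H]3[C@@H]21 | intermediate (not isolated)
10 | meso-(cis,anti,cis,anti,cis)-tetracyclo[6.4.0.0(2,7).0(3,6)]dodec-10-ene | C1=CC[C@@H]2[C@H](C1)[C@H]1[C@@H]3CC[C@@H]3[C@@H]21 | intermediate
11 | meso-10,11-epoxytetracyclo[6.4.0.0(2,7).0(3,6)]dodecane (oxirane cis to H-1/H-8, anti to ring A) | [C@H]14O[C@@H]4C[C@@H]2[C@H](C1)[C@H]1[C@@H]3CC[C@@H]3[C@@H]21 | intermediate
12 | lithium (10S)-tetracyclo[6.4.0.0(2,7).0(3,6)]dodec-11-en-10-olate (ladder configuration as in 20) | [Li+].[O-][C@@H]1C=C[C@@H]2[C@H](C1)[C@H]1[C@@H]3CC[C@@H]3[C@@H]21 | intermediate (not isolated)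
13 | (10S)-tetracyclo[6.4.0.0(2,7).0(3,6)]dodec-11-en-10-yl pivalate (ladder configuration as in 20; C–O convex) | CC(C)(C)C(=O)O[C@@H]1C=C[C@@H]2[C@H](C1)[C@H]1[C@@H]3CC[C@@H]3[C@@H]21 | intermediate
14 | 2,2-dimethyl-1,3-dioxan-5-ol | CC1(C)OCC(O)CO1 | starting material
15 | 1,8-dibromooctane | BrCCCCCCCCBr | starting material
16 | 5-[(8-bromooctyl)oxy]-2,2-dimethyl-1,3-dioxane | CC1(C)OCC(CO1)OCCCCCCCCBr | intermediate
17 | {8-[(2,2-dimethyl-1,3-dioxan-5-yl)oxy]octyl}magnesium bromide | CC1(C)OCC(CO1)OCCCCCCCC[Mg]Br | intermediate (not isolated)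
18 | 5-({8-[(10R)-tetracyclo[6.4.0.0(2,7).0(3,6)]dodec-11-en-10-yl]octyl}oxy)-2,2-dimethyl-1,3-dioxane (chain cis to ring A; ladder as in 20) | CC1(C)OCC(CO1)OCCCCCCCC[C@H]1C=C[C@@H]2[C@H](C1)[C@H]1[C@@H]3CC[C@@H]3[C@@H]21 | intermediate
19 | 5-({8-[(1R,2S,3S,6R,7R,8S,10S)-tetracyclo[6.4.0.0(2,7).0(3,6)]dodecan-10-yl]octyl}oxy)-2,2-dimethyl-1,3-dioxane | CC1(C)OCC(CO1)OCCCCCCCC[C@H]1CC[C@@H]2[C@H](C1)[C@H]1[C@@H]3CC[C@@H]3[C@@H]21 | intermediate
20 | 2-({8-[(1R,2S,3S,6R,7R,8S,10S)-tetracyclo[6.4.0.0(2,7).0(3,6)]dodecan-10-yl]octyl}oxy)propane-1,3-diol | OCC(CO)OCCCCCCCC[C@H]1CC[C@@H]2[C@H](C1)[C@H]1[C@@H]3CC[C@@H]3[C@@H]21 | target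

**Totals**
- Total step count: 12
- Longest linear sequence: 11 (steps 1–8 and 10–12)

**Steps most likely to fail**

1. Step 4 (proposed new method). The enoates may isomerize E/Z without closing, close in the crossed 1,5/2,6 sense, or lose ring A by cleavage or Cope rearrangement of the bis-allylic C2–C7 bond. The fallback builds rings B and C one after the other by known reactions, setting out from diol 4. MsCl/Et3N gives bis(mesylate) F1, which Na2S closes to the cis-fused thiolane F2. α-Chlorination (NCS) and S-selective oxidation (H2O2, cat. Na2WO4) give α-chloro sulfone F3, and KOtBu effects Ramberg–Bäcklund contraction to cyclobutene F4 (ring B). Sensitized [2+2] photocycloaddition of maleic anhydride 1 to the strained cyclobutene double bond from its exo face gives anhydride F5 (ring C, anti), and aqueous hydrolysis comes back to the route at diacid 8.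

2. Step 10. Attack at the γ-terminus C12 or E2 elimination could erode regio- and stereocontrol at C10. The fallback sets C10 by hydrogenation instead of substitution, setting out from epoxide 11. The rearrangement of step 8 with an aqueous quench gives allylic alcohol F6, and Dess–Martin oxidation gives enone F7. 1,4-Reduction with K-Selectride and trapping of the enolate with PhNTf2 give enol triflate F8. Iron-catalysed Kumada-type coupling (Fe(acac)3, THF/NMP) with Grignard reagent 17 gives the trisubstituted alkene F9. Homogeneous hydrogenation ([Ir(cod)(PCy3)(py)]PF6, H2) from the convex face comes back to the route at 19.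

3. Step 1. Hydrogen abstraction from the doubly allylic CH2 groups of 2 and unselective closure of the 1,4-biradical (trans ring fusion) may cut the amount of cis,anti,cis adduct. The fallback builds the six-membered ring thermally on a preformed cyclobutene, setting out from maleic anhydride 1. Sensitized [2+2] photocycloaddition with acetylene gives cis-cyclobut-3-ene-1,2-dicarboxylic anhydride F10. Diels–Alder reaction with buta-1,3-diene (sealed tube, toluene, about 140 °C) on the face anti to the anhydride ring comes back to the route at 3, with the cis ring fusion fixed by the suprafacial cycloaddition.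

Further compounds
F1 | step 4 | meso-cis,anti,cis-bicyclo[4.2.0]oct-3-ene-7,8-diylbis(methylene) dimethanesulfonate | C1=CC[C@@H]2[C@H](C1)[C@@H](COS(C)(=O)=O)[C@H]2COS(C)(=O)=O
F2 | step 4 | meso cis,anti,cis-fused thiolane (cyclohexene / cyclobutane / tetrahydrothiophene) | C1=CC[C@@H]2[C@H](C1)[C@H]1CSC[C@@H]21
F3 | step 4 | α-chloro sulfone of F2 (racemic, epimers at CHCl) | C1=CC[C@@H]2[C@H](C1)[C@H]1C(Cl)S(=O)(=O)C[C@@H]21
F4 | step 4 | meso-cis,anti,cis-tricyclo[6.2.0.0(2,7)]deca-4,9-diene | C1=CC[C@@H]2[C@H](C1)[C@H]1C=C[C@@H]21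
F5 | step 4 | meso-tetracyclo[6.4.0.0(2,7).0(3,6)]dodec-10-ene-4,5-dicarboxylic anhydride (exo, rings anti) | C1=CC[C@@H]2[C@H](C1)[C@H]1[C@@H]3[C@H]4C(=O)OC(=O)[C@H]4[C@@H]3[C@@H]21
F6 | step 10 | (10S)-tetracyclo[6.4.0.0(2,7).0(3,6)]dodec-11-en-10-ol | O[C@@H]1C=C[C@@H]2[C@H](C1)[C@H]1[C@@H]3CC[C@@H]3[C@@H]21
F7 | step 10 | tetracyclo[6.4.0.0(2,7).0(3,6)]dodec-11-en-10-one (ladder as in 20) | O=C1C=C[C@@H]2[C@H](C1)[C@H]1[C@@H]3CC[C@@H]3[C@@H]21
F8 | step 10 | tetracyclo[6.4.0.0(2,7).0(3,6)]dodec-10-en-10-yl trifluoromethanesulfonate (ladder as in 20) | O=S(=O)(OC1=CC[C@@H]2[C@H](C1)[C@H]1[C@@H]3CC[C@@H]3[C@@H]21)C(F)(F)F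
F9 | step 10 | 5-{[8-(tetracyclo[6.4.0.0(2,7).0(3,6)]dodec-10-en-10-yl)octyl]oxy}-2,2-dimethyl-1,3-dioxane (ladder as in 20) | CC1(C)OCC(CO1)OCCCCCCCCC1=CC[C@@H]2[C@H](C1)[C@H]1[C@@H]3CC[C@@H]3[C@@H]21
F10 | step 1 | cis-cyclobut-3-ene-1,2-dicarboxylic anhydride | O=C1OC(=O)[C@H]2C=C[C@@H]12
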